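**Plan**

1. Core numbering used throughout: C1 (carries the guaiacyl ring), O2, C3, C3a, C4 (carries the second aryl ring), O5, C6, C6a. Retrosynthetic cuts, in order: the four silyl ethers; O2–C3 (the ether comes from a C3 lactone); the C3a–H/C4–H pair (from a C3a=C4 enol ether); O5–C6, which contracts ring C3a–C4–O5–C6–C6a to the cyclopropane C3a–C6–C6a; then C3a–C6/C3a–C6a (carbenoid), C3a–C4 (Claisen), C7''–C8'' (aldol) and ArO–C8'' (alkylation).
2. Enabling feature: O5 and C4 are the oxygen and carbon of an aryl ketone on C3a, and C3 is a lactone carbonyl on the same carbon. C3a–C6–C6a is therefore a doubly activated cyclopropyl ketone with an unsubstituted CH2 (C6), which can undergo Cloke–Wilson ring expansion to the five-membered C3a=C4 enol ether.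
3. Forward order: the side-chain benzoate and the (R)-allylic acetate are joined by Claisen condensation. One carbenoid event closes the lactone ring (C1, O2, C3, C3a, C6a) and the cyclopropane. Ring expansion gives the second ring, and hydrogenation, lactone reduction and re-closure as the ether finish the core.
4. Stereochemistry: C7''/C8'' from an Evans syn aldol; C1 from a lipase resolution; C6a from substrate-controlled cyclopropanation (aryl anti to the cyclopropane CH2); C3a and C4 from syn hydrogenation of the cis-fused bicycle, which puts H-4 exo and the C4 aryl endo.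

Key step: step 13

Assumption: the SMILES is read as the (1R,3aS,4S,6aS) core, with the guaiacyl ring exo at C1 and the other aryl ring endo at C4 (cis to C3), carrying a threo (7''R,8''R) arylglycerol β-aryl ether.

Abbreviations in names: TBS = tert-butyldimethylsilyl; ArG = 4-(TBS-oxy)-3-methoxyphenyl; ArS = 4-{[(1R,2R)-1,3-bis(TBS-oxy)-1-[4-(TBS-oxy)-3,5-dimethoxyphenyl]propan-2-yl]oxy}-3,5-dimethoxyphenyl.

**Route**

Step 1
Reactants: 1 (S)-4-benzyloxazolidin-2-one; 2 bromoacetyl bromide
Product: 3 (S)-4-benzyl-3-(bromoacetyl)oxazolidin-2-one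
Conditions: n-BuLi, THF, −78 °C; then 2, −78 → 0 °C
Reagents that add atoms: none
Why: N-acylation of the lithiated oxazolidinone (standard imide formation), the acyl bromide reacting far faster than the alkyl bromide.

Step 2
Reactants: 3; 4 methyl syringate (methyl 4-hydroxy-3,5-dimethoxybenzoate)
Product: 5 methyl 4-{2-[(S)-4-benzyl-2-oxooxazolidin-3-yl]-2-oxoethoxy}-3,5-dimethoxybenzoate
Conditions: K2CO3, acetone, rt
Reagents that add atoms: none
Why: Williamson etherification, the phenoxide displacing the activated α-bromide by SN2 while the mild carbonate base leaves imide and ester intact.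

Step 3
Reactants: 6 syringaldehyde (4-hydroxy-3,5-dimethoxybenzaldehyde)
Product: 7 4-(TBS-oxy)-3,5-dimethoxybenzaldehyde
Conditions: TBSCl, imidazole, DMF, rt
Reagents that add atoms: tert-butyldimethylsilyl chloride, CC(C)(C)[Si](C)(C)Cl
Why: imidazole-promoted silylation of the phenol, needed so that the aldehyde tolerates the boron aldol and later base.

Step 4
Reactants: 5; 7
Product: 9 methyl 4-{[(2S,3R)-1-[(S)-4-benzyl-2-oxooxazolidin-3-yl]-3-hydroxy-1-oxo-3-[4-(TBS-oxy)-3,5-dimethoxyphenyl]propan-2-yl]oxy}-3,5-dimethoxybenzoate, via dibutylboron Z-enolate 8 (not isolated)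
Conditions: Bu2BOTf, i-Pr2NEt, CH2Cl2, −78 → 0 °C; then 7, −78 → 0 °C; pH 7 buffer, MeOH, H2O2
Reagents that add atoms: none
Why: Evans syn aldol through the Z-boron enolate and a Zimmerman–Traxler chair, the (S)-benzyl auxiliary shielding one enolate face so that both new centres (the future C8'' and C7'') are set as the syn (2S,3R) pair.

Step 5
Reactants: 9
Product: 10 methyl 4-{[(1R,2R)-1,3-dihydroxy-1-[4-(TBS-oxy)-3,5-dimethoxyphenyl]propan-2-yl]oxy}-3,5-dimethoxybenzoate
Conditions: NaBH4, THF/H2O, 0 °C → rt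
Reagents that add atoms: none
Why: borohydride reductive cleavage of the N-acyl oxazolidinone, which is far more electrophilic than the aryl methyl ester, gives the threo 1,3-diol without touching either stereocentre.

Step 6
Reactants: 10
Product: 11 methyl 4-{[(1R,2R)-1,3-bis(TBS-oxy)-1-[4-(TBS-oxy)-3,5-dimethoxyphenyl]propan-2-yl]oxy}-3,5-dimethoxybenzoate (ArS–CO2Me)
Conditions: TBSOTf, 2,6-lutidine, CH2Cl2, −78 → 0 °C
Reagents that add atoms: tert-butyldimethylsilyl triflate, CC(C)(C)[Si](C)(C)OS(=O)(=O)C(F)(F)F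
Why: silyl triflate silylation of the primary and the hindered benzylic hydroxyl, giving one protecting-group type for a single final deprotection.

Step 7
Reactants: 12 vanillin
Product: 13 4-(TBS-oxy)-3-methoxybenzaldehyde
Conditions: TBSCl, imidazole, DMF, rt
Reagents that add atoms: tert-butyldimethylsilyl chloride, CC(C)(C)[Si](C)(C)Cl
Why: imidazole-promoted silylation of the phenol before organometallic addition.

Step 8
Reactants: 13; 14 vinylmagnesium bromide
Product: 15 racemic 1-ArG-prop-2-en-1-ol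
Conditions: THF, −78 → 0 °C; aq. NH4Cl
Reagents that add atoms: none
Why: Grignard 1,2-addition to the aldehyde gives the racemic aryl vinyl carbinol.

Step 9
Reactants: 15; 16 vinyl acetate
Product: 17 (R)-1-ArG-prop-2-en-1-yl acetate
Conditions: Novozym 435 (immobilised Candida antarctica lipase B), MTBE, 30 °C, stopped near half conversion; chromatography from the unreacted (S)-alcohol
Reagents that add atoms: none
Why: lipase-catalysed kinetic resolution by irreversible transesterification, the enzyme acylating the enantiomer with aryl as the large and vinyl as the medium group arranged as in (R)-1-phenylethanol, which sets the future C1 as R.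

Step 10
Reactants: 17; 11
Product: 19 (R)-1-ArG-prop-2-en-1-yl 3-ArS-3-oxopropanoate, via lithium enolate of acetate 17 18 (not isolated)
Conditions: LiN(SiMe3)2 (3.5 equiv), THF, −78 °C; then 11, −78 → −30 °C; AcOH
Reagents that add atoms: none
Why: crossed Claisen condensation of the ester enolate with the non-enolisable aryl methyl ester (forming C3a–C4), driven by deprotonation of the β-keto ester by excess amide base, at a temperature where the allylic ester enolate should not rearrange.

Step 11
Reactants: 19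
Product: 20 (R)-1-ArG-prop-2-en-1-yl 2-diazo-3-ArS-3-oxopropanoate
Conditions: 4-acetamidobenzenesulfonyl azide, Et3N, MeCN, 0 °C → rt
Reagents that add atoms: 4-acetamidobenzenesulfonyl azide, CC(=O)Nc1ccc(cc1)S(=O)(=O)N=[N+]=[N-]
Why: Regitz diazo transfer to the doubly activated methylene.

Step 12
Reactants: 20
Product: 21 (1S,4R,5R)-1-(ArS-carbonyl)-4-ArG-3-oxabicyclo[3.1.0]hexan-2-one (aryl at C4 anti to the cyclopropane CH2; bicycle C1 = core C3a, C5 = core C6a, C6 = core C6)
Conditions: Rh2(OAc)4 (1 mol %), CH2Cl2, 40 °C, slow addition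
Reagents that add atoms: none
Why: intramolecular cyclopropanation of the terminal alkene by the rhodium carbenoid, where the ester tether enforces the cis-fused bicyclic lactone and the existing carbinol centre should steer its aryl group to the exo face, anti to the new cyclopropane CH2, thereby setting core C6a relative to C1.

Step 13
Reactants: 21
Product: 23 (1R,6aS)-1-ArG-4-ArS-6,6a-dihydro-1H-furo[3,4-c]furan-3-one (core numbering; C3a=C4 enol ether), via sodium enolate of the 4-(iodomethyl) β-keto lactone 22 (not isolated)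
Conditions: NaI (0.3 equiv), acetone, 56 °C
Reagents that add atoms: none
Why: Cloke–Wilson rearrangement under nucleophilic catalysis: iodide opens the doubly activated cyclopropane by SN2 attack at its only unsubstituted carbon (the CH2, core C6) to give the β-keto lactone enolate 22, whose ketone oxygen then displaces iodide from the same CH2, so the three-membered ring C3a–C6–C6a grows by the aroyl C=O into the five-membered ring C3a=C4–O5–C6–C6a and iodide is released. The closest known reaction type is the iodide- or amine-catalysed Cloke–Wilson rearrangement of 1-acylcyclopropane-1-carboxylates to 4,5-dihydrofuran-3-carboxylates (homoconjugate addition followed by enolate O-alkylation). The new ring closes in the 5-exo-tet mode. No stereocentre is created: C1 and C6a are untouched and keep their configuration, while C3a and C4 are left trigonal so that the next step can set both from one face. The step needs regioselectivity in three respects and the substrate secures each: iodide attacks the primary CH2 and not the ring-fusion CH; C-alkylation of 22 only regenerates 21 and is a reversible dead end; closure through the lactone carbonyl oxygen would give a bridged anti-Bredt ketene acetal, which leaves closure through the ketone oxygen, to the conjugated vinylogous carbonate 23 with its lactone intact, as the thermodynamic outcome.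

Step 14
Reactants: 23
Product: 24 (1R,3aR,4S,6aS)-1-ArG-4-ArS-tetrahydro-1H-furo[3,4-c]furan-3-one (core numbering; lactone C3=O; 1-aryl exo and 4-aryl endo)
Conditions: H2 (4 atm), Rh/Al2O3 (5 %), EtOAc, rt
Reagents that add atoms: none
Why: heterogeneous syn hydrogenation of the tetrasubstituted enol ether, in which the cis ring fusion demands hydrogen delivery to C3a on the face of H-6a and syn addition then places H-4 on the same exo face, setting C3a and C4 with the C4 aryl endo, rhodium on alumina being chosen to spare the benzylic C–O bonds.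

Step 15
Reactants: 24
Product: 25 {(2S,3S,4S)-2-ArS-4-[(R)-hydroxy(ArG)methyl]tetrahydrofuran-3-yl}methanol
Conditions: LiBH4, THF, 0 °C → rt
Reagents that add atoms: none
Why: hydride reduction of the lactone to the 1,4-diol, with no stereocentre touched and the aryl silyl ethers stable to borohydride.

Step 16
Reactants: 25
Product: 27 (1R,3aS,4S,6aS)-1-ArG-4-ArS-tetrahydro-1H,3H-furo[3,4-c]furan, via primary mesylate of diol 25 26 (not isolated)
Conditions: MsCl (1.1 equiv), pyridine, 0 °C → rt
Reagents that add atoms: none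
Why: selective sulfonylation of the primary alcohol followed by intramolecular Williamson etherification (5-exo-tet) by the benzylic hydroxyl, whose C–O bond is never broken, so C1 keeps its configuration and the endo C4 ether is not exposed to acid.

Step 17
Reactants: 27
Product: 28 (1R,3aS,4S,6aS)-1-(4-hydroxy-3-methoxyphenyl)-4-{4-[(1R,2R)-1,3-dihydroxy-1-(4-hydroxy-3,5-dimethoxyphenyl)propan-2-yl]oxy-3,5-dimethoxyphenyl}tetrahydro-1H,3H-furo[3,4-c]furan
Conditions: Bu4NF, AcOH, THF, 0 °C → rt
Reagents that add atoms: none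
Why: fluoride cleavage of the two aryl and two alkyl silyl ethers in one operation, buffered with acetic acid so that neither base nor acid can epimerise the benzylic ether centres.

**Compound list**

1 | (S)-4-benzyloxazolidin-2-one | O=C1OC[C@H](Cc2ccccc2)N1 | starting material
2 | bromoacetyl bromide | BrCC(Br)=O | starting material
3 | (S)-4-benzyl-3-(bromoacetyl)oxazolidin-2-one | O=C1OC[C@H](Cc2ccccc2)N1C(=O)CBr | intermediate
4 | methyl syringate | COC(=O)c1cc(OC)c(O)c(OC)c1 | starting material
5 | methyl 4-{2-[(S)-4-benzyl-2-oxooxazolidin-3-yl]-2-oxoethoxy}-3,5-dimethoxybenzoate | COC(=O)c1cc(OC)c(OCC(=O)N2C(=O)OC[C@@H]2Cc3ccccc3)c(OC)c1 | intermediate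
6 | syringaldehyde | COc1cc(C=O)cc(OC)c1O | starting material
7 | 4-(TBS-oxy)-3,5-dimethoxybenzaldehyde | COc1cc(C=O)cc(OC)c1O[Si](C)(C)C(C)(C)C | intermediate
8 | dibutylboron Z-enolate of 5 | CCCCB(CCCC)O/C(=C\Oc1c(OC)cc(cc1OC)C(=O)OC)N1C(=O)OC[C@@H]1Cc1ccccc1 | intermediate
9 | (2S,3R) syn-aldol adduct of 5 and 7 | COC(=O)c1cc(OC)c(O[C@H](C(=O)N2C(=O)OC[C@@H]2Cc3ccccc3)[C@H](O)c4cc(OC)c(O[Si](C)(C)C(C)(C)C)c(OC)c4)c(OC)c1 | intermediate
10 | methyl 4-{[(1R,2R)-1,3-dihydroxy-1-[4-(TBS-oxy)-3,5-dimethoxyphenyl]propan-2-yl]oxy}-3,5-dimethoxybenzoate | COC(=O)c1cc(OC)c(O[C@H](CO)[C@H](O)c2cc(OC)c(O[Si](C)(C)C(C)(C)C)c(OC)c2)c(OC)c1 | intermediate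
11 | ArS–CO2Me (tris-TBS ester) | COC(=O)c1cc(OC)c(O[C@H](CO[Si](C)(C)C(C)(C)C)[C@H](O[Si](C)(C)C(C)(C)C)c2cc(OC)c(O[Si](C)(C)C(C)(C)C)c(OC)c2)c(OC)c1 | intermediate
12 | vanillin | COc1cc(C=O)ccc1O | starting material
13 | 4-(TBS-oxy)-3-methoxybenzaldehyde | COc1cc(C=O)ccc1O[Si](C)(C)C(C)(C)C | intermediate
14 | vinylmagnesium bromide | C=C[Mg]Br | starting material
15 | racemic 1-ArG-prop-2-en-1-ol | COc1cc(C(O)C=C)ccc1O[Si](C)(C)C(C)(C)C | intermediate
16 | vinyl acetate | CC(=O)OC=C | starting material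
17 | (R)-1-ArG-prop-2-en-1-yl acetate | COc1cc([C@@H](C=C)OC(C)=O)ccc1O[Si](C)(C)C(C)(C)C | intermediate
18 | lithium enolate of 17 | COc1cc([C@@H](C=C)OC(=C)O[Li])ccc1O[Si](C)(C)C(C)(C)C | intermediate
19 | (R)-1-ArG-prop-2-en-1-yl 3-ArS-3-oxopropanoate | COc1cc([C@@H](C=C)OC(=O)CC(=O)c2cc(OC)c(O[C@H](CO[Si](C)(C)C(C)(C)C)[C@H](O[Si](C)(C)C(C)(C)C)c3cc(OC)c(O[Si](C)(C)C(C)(C)C)c(OC)c3)c(OC)c2)ccc1O[Si](C)(C)C(C)(C)C | intermediate
20 | (R)-1-ArG-prop-2-en-1-yl 2-diazo-3-ArS-3-oxopropanoate | COc1cc([C@@H](C=C)OC(=O)C(=[N+]=[N-])C(=O)c2cc(OC)c(O[C@H](CO[Si](C)(C)C(C)(C)C)[C@H](O[Si](C)(C)C(C)(C)C)c3cc(OC)c(O[Si](C)(C)C(C)(C)C)c(OC)c3)c(OC)c2)ccc1O[Si](C)(C)C(C)(C)C | intermediate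
21 | (1S,4R,5R)-1-(ArS-carbonyl)-4-ArG-3-oxabicyclo[3.1.0]hexan-2-one | COc1cc([C@@H]2OC(=O)[C@@]3(C(=O)c4cc(OC)c(O[C@H](CO[Si](C)(C)C(C)(C)C)[C@H](O[Si](C)(C)C(C)(C)C)c5cc(OC)c(O[Si](C)(C)C(C)(C)C)c(OC)c5)c(OC)c4)C[C@@H]23)ccc1O[Si](C)(C)C(C)(C)C | intermediate
22 | sodium enolate of (4R,5R)-3-(ArS-carbonyl)-4-(iodomethyl)-5-ArG-dihydrofuran-2(3H)-one | COc1cc([C@@H]2OC(=O)C(=C([O-])c3cc(OC)c(O[C@H](CO[Si](C)(C)C(C)(C)C)[C@H](O[Si](C)(C)C(C)(C)C)c4cc(OC)c(O[Si](C)(C)C(C)(C)C)c(OC)c4)c(OC)c3)[C@H]2CI)ccc1O[Si](C)(C)C(C)(C)C.[Na+] | intermediate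
23 | (1R,6aS)-1-ArG-4-ArS-6,6a-dihydro-1H-furo[3,4-c]furan-3-one | COc1cc([C@@H]2OC(=O)C3=C(c4cc(OC)c(O[C@H](CO[Si](C)(C)C(C)(C)C)[C@H](O[Si](C)(C)C(C)(C)C)c5cc(OC)c(O[Si](C)(C)C(C)(C)C)c(OC)c5)c(OC)c4)OC[C@@H]23)ccc1O[Si](C)(C)C(C)(C)C | intermediate
24 | (1R,3aR,4S,6aS)-1-ArG-4-ArS-tetrahydro-1H-furo[3,4-c]furan-3-one | COc1cc([C@@H]2OC(=O)[C@@H]3[C@H]2CO[C@@H]3c4cc(OC)c(O[C@H](CO[Si](C)(C)C(C)(C)C)[C@H](O[Si](C)(C)C(C)(C)C)c5cc(OC)c(O[Si](C)(C)C(C)(C)C)c(OC)c5)c(OC)c4)ccc1O[Si](C)(C)C(C)(C)C | intermediate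
25 | {(2S,3S,4S)-2-ArS-4-[(R)-hydroxy(ArG)methyl]tetrahydrofuran-3-yl}methanol | COc1cc([C@H](O)[C@@H]2CO[C@H](c3cc(OC)c(O[C@H](CO[Si](C)(C)C(C)(C)C)[C@H](O[Si](C)(C)C(C)(C)C)c4cc(OC)c(O[Si](C)(C)C(C)(C)C)c(OC)c4)c(OC)c3)[C@@H]2CO)ccc1O[Si](C)(C)C(C)(C)C | intermediate
26 | primary mesylate of 25 | COc1cc([C@H](O)[C@@H]2CO[C@H](c3cc(OC)c(O[C@H](CO[Si](C)(C)C(C)(C)C)[C@H](O[Si](C)(C)C(C)(C)C)c4cc(OC)c(O[Si](C)(C)C(C)(C)C)c(OC)c4)c(OC)c3)[C@@H]2COS(C)(=O)=O)ccc1O[Si](C)(C)C(C)(C)C | intermediate
27 | (1R,3aS,4S,6aS)-1-ArG-4-ArS-tetrahydro-1H,3H-furo[3,4-c]furan | COc1cc([C@@H]2OC[C@@H]3[C@H]2CO[C@@H]3c4cc(OC)c(O[C@H](CO[Si](C)(C)C(C)(C)C)[C@H](O[Si](C)(C)C(C)(C)C)c5cc(OC)c(O[Si](C)(C)C(C)(C)C)c(OC)c5)c(OC)c4)ccc1O[Si](C)(C)C(C)(C)C | intermediate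
28 | CNP0317965.1 | COc1cc([C@@H]2OC[C@@H]3[C@H]2CO[C@@H]3c2cc(OC)c(O[C@H](CO)[C@H](O)c3cc(OC)c(O)c(OC)c3)c(OC)c2)ccc1O | target

**Step count and risks**

Total steps: 17. Longest linear sequence: 13 steps (1, 2, 4, 5, 6, 10, 11, 12, 13, 14, 15, 16, 17).

Three steps most likely to fail:

Step 12. The carbenoid may add with poor facial selectivity with respect to the carbinol centre, or may be diverted into aromatic cycloaddition with the electron-rich aryl ring of the ester. The fallback sets out from β-keto ester 19, without diazo transfer, and closes the cyclopropane by oxidative radical cyclisation with Mn(OAc)3·2H2O and Cu(OAc)2·H2O in AcOH/EtOH at rt. The enolate radical formed by trivalent manganese cyclises 5-exo through a chair-like transition state with the aryl group pseudo-equatorial, and the primary radical is then oxidised by divalent copper and closed onto the dicarbonyl carbon. This comes back to the route at cyclopropane 21 and makes no new compound (F0).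

Step 14. Reduction of the deactivated tetrasubstituted double bond may be slow, and forcing it may cause hydrogenolysis of the benzylic lactone C–O bond or ring saturation. The fallback sets out from 23 and reduces the unsaturated lactone first, with i-Bu2AlH in CH2Cl2 at −78 → 0 °C, to {(4S)-2-ArS-4-[(R)-hydroxy(ArG)methyl]-4,5-dihydrofuran-3-yl}methanol F1. Its double bond is now an electron-rich, unconjugated enol ether and should take up hydrogen readily (H2 1 atm, Rh/Al2O3, EtOAc with a trace of Et3N) from the face opposite the C4 carbinol substituent of the monocyclic ring. This gives the all-cis diol and comes back to the route at 25.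

Step 10. The allylic ester enolate may self-condense or rearrange faster than it is acylated by the electron-rich benzoate. The fallback sets out from 11, which is condensed with the lithium enolate of tert-butyl acetate (LiN(i-Pr)2, THF, −78 → 0 °C; a cheap partner usable in excess) to give tert-butyl 3-ArS-3-oxopropanoate F2. Acetate 17 is cleaved with i-Bu2AlH (CH2Cl2, −78 °C) to (R)-1-ArG-prop-2-en-1-ol F3. Heating F2 with F3 in toluene at 100 °C generates the aroylketene, which the alcohol traps, and the sequence comes back to the route at 19.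

**Further compounds**

F0 | step 12 | none | none
F1 | step 14 | {(4S)-2-ArS-4-[(R)-hydroxy(ArG)methyl]-4,5-dihydrofuran-3-yl}methanol | COc1cc([C@H](O)[C@@H]2COC(c3cc(OC)c(O[C@H](CO[Si](C)(C)C(C)(C)C)[C@H](O[Si](C)(C)C(C)(C)C)c4cc(OC)c(O[Si](C)(C)C(C)(C)C)c(OC)c4)c(OC)c3)=C2CO)ccc1O[Si](C)(C)C(C)(C)C
F2 | step 10 | tert-butyl 3-ArS-3-oxopropanoate | CC(C)(C)OC(=O)CC(=O)c1cc(OC)c(O[C@H](CO[Si](C)(C)C(C)(C)C)[C@H](O[Si](C)(C)C(C)(C)C)c2cc(OC)c(O[Si](C)(C)C(C)(C)C)c(OC)c2)c(OC)c1
F3 | step 10 | (R)-1-ArG-prop-2-en-1-ol | COc1cc([C@@H](C=C)O)ccc1O[Si](C)(C)C(C)(C)C
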